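**Plan**

- Retrosynthesis: the three silyl ethers come off last. Ring C is then cut at C2–C3, giving an open α-diazoketone in which C3 is the diazo carbon on the C4 carbonyl and C2 is the CH2 of a benzyl aryl ether on O1.
- Enabling feature: C2–H is α to O1 and benzylic to the 4-oxygenated ring B, and lies 1,6 to C3 across C4–C4a–C8a–O1. The acyl group on C4a has only O1 and the silylated O5 as ortho neighbours; the geranyl chain on C6 is meta to C4a and cannot reach C3.
- Further cuts: O1–CH2 (Mitsunobu ether between ring A phenol and ring B benzylic alcohol), C3=N2 (diazo transfer onto the acetyl group), C6–C1'' (C-geranylation of phloroacetophenone).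
- Forward order: ring A is bought as 2,4,6-trihydroxyacetophenone, C-geranylated, silylated at O7, etherified at O1 with the ring B alcohol, silylated at O5 and converted to the diazoketone. Ring C closes last by C–H insertion, then desilylation.
- Because O1–C2 exists before ring C closes, the 6- versus 8-geranyl question is settled at the etherification (less hindered ortho phenol), not at ring closure.
- Stereochemistry: C2 (S) is set in the ring closure by a chiral dirhodium carboxylate that selects one of the two enantiotopic benzylic hydrogens; no later step exposes C2 to base.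

Key step: step 8

Assumption: the sense of induction of Rh2(PTTL)4 in this closure is not secured by a close analogue. The route is written for the catalyst antipode that takes the pro-S hydrogen; the first run shows which one this is.

Abbreviations: TBS = tert-butyldimethylsilyl; geranyl = (2E)-3,7-dimethylocta-2,6-dien-1-yl.

**Route**

Step 1
Reactants: 1 syringaldehyde (4-hydroxy-3,5-dimethoxybenzaldehyde)
Product: 2 4-(TBS-oxy)-3,5-dimethoxybenzaldehyde
Conditions: TBSCl, imidazole, DMF, rt
Reagents that add atoms: tert-butyldimethylsilyl chloride, CC(C)(C)[Si](C)(C)Cl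
Why: O-silylation of an acidic phenol with a silyl chloride and imidazole should proceed cleanly despite the two flanking methoxy groups.

Step 2
Reactants: 2 4-(TBS-oxy)-3,5-dimethoxybenzaldehyde
Product: 3 [4-(TBS-oxy)-3,5-dimethoxyphenyl]methanol
Conditions: NaBH4, EtOH/THF, 0 °C
Reagents that add atoms: none
Why: Borohydride reduction of an aryl aldehyde is fast at 0 °C and should leave the aryl silyl ether untouched.

Step 3
Reactants: 4 2,4,6-trihydroxyacetophenone; 5 geranyl bromide
Product: 6 1-(3-geranyl-2,4,6-trihydroxyphenyl)ethan-1-one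
Conditions: DBU, THF, 0 °C to rt, slow addition of 5 to a slight excess of 4
Reagents that add atoms: none
Why: C-allylation of the ambident phloroglucinol-type phenoxide at a ring carbon flanked by two oxygens (SN2 at the primary allylic bromide, E geometry retained) should give the known mono-C-geranyl ketone.

Step 4
Reactants: 6 1-(3-geranyl-2,4,6-trihydroxyphenyl)ethan-1-one
Product: 7 1-[3-geranyl-2,6-dihydroxy-4-(TBS-oxy)phenyl]ethan-1-one
Conditions: TBSCl (1.0 equiv), imidazole, CH2Cl2, −20 to 0 °C
Reagents that add atoms: tert-butyldimethylsilyl chloride, CC(C)(C)[Si](C)(C)Cl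
Why: Regioselective O-silylation: the 4-OH is para to the acetyl group, outside the chelate and the most acidic phenol, so one equivalent of silyl chloride should take it first.

Step 5
Reactants: 7 1-[3-geranyl-2,6-dihydroxy-4-(TBS-oxy)phenyl]ethan-1-one; 3 [4-(TBS-oxy)-3,5-dimethoxyphenyl]methanol
Product: 8 1-[3-geranyl-2-hydroxy-4-(TBS-oxy)-6-{[4-(TBS-oxy)-3,5-dimethoxyphenyl]methoxy}phenyl]ethan-1-one
Conditions: PPh3, DIAD, THF, 0 °C to rt
Reagents that add atoms: none
Why: Mitsunobu etherification under neutral conditions should alkylate the ortho phenol next to the ring hydrogen and not the one wedged between acetyl and geranyl, which places the benzylic carbon on the oxygen that becomes O1 and fixes the 6-geranyl pattern.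

Step 6
Reactants: 8 1-[3-geranyl-2-hydroxy-4-(TBS-oxy)-6-{[4-(TBS-oxy)-3,5-dimethoxyphenyl]methoxy}phenyl]ethan-1-one
Product: 9 1-[3-geranyl-2,4-bis(TBS-oxy)-6-{[4-(TBS-oxy)-3,5-dimethoxyphenyl]methoxy}phenyl]ethan-1-one
Conditions: TBSOTf, 2,6-lutidine, CH2Cl2, −78 to 0 °C
Reagents that add atoms: tert-butyldimethylsilyl trifluoromethanesulfonate, CC(C)(C)[Si](C)(C)OS(=O)(=O)C(F)(F)F
Why: O-silylation with a silyl triflate and a hindered pyridine base should cap the last, chelated and hindered phenol without enolising the ketone.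

Step 7
Reactants: 9 1-[3-geranyl-2,4-bis(TBS-oxy)-6-{[4-(TBS-oxy)-3,5-dimethoxyphenyl]methoxy}phenyl]ethan-1-one
Product: 11 2-diazo-1-[3-geranyl-2,4-bis(TBS-oxy)-6-{[4-(TBS-oxy)-3,5-dimethoxyphenyl]methoxy}phenyl]ethan-1-one, via trifluoroacetyl diketone 10 (not isolated)
Conditions: LiHMDS, THF, −78 °C, then CF3CO2CH2CF3; cold dilute aq. HCl work-up; then 4-acetamidobenzenesulfonyl azide, Et3N, H2O (1 equiv), MeCN, rt
Reagents that add atoms: 4-acetamidobenzenesulfonyl azide, CC(=O)Nc1ccc(cc1)S(=O)(=O)N=[N+]=[N-] (the two nitrogen atoms of 11); 2,2,2-trifluoroethyl trifluoroacetate, O=C(OCC(F)(F)F)C(F)(F)F (the trifluoroacetyl group of 10, lost again on the way to 11)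
Why: Detrifluoroacetylative Regitz-type diazo transfer: the kinetic lithium enolate of the methyl ketone is C-trifluoroacetylated, and the activated 1,3-diketone then accepts the diazo group from the sulfonyl azide with loss of the trifluoroacetyl group as its sulfonamide.

Step 8
Reactants: 11 2-diazo-1-[3-geranyl-2,4-bis(TBS-oxy)-6-{[4-(TBS-oxy)-3,5-dimethoxyphenyl]methoxy}phenyl]ethan-1-one
Product: 12 (2S)-6-geranyl-5,7-bis(TBS-oxy)-2-[4-(TBS-oxy)-3,5-dimethoxyphenyl]chroman-4-one
Conditions: Rh2(PTTL)4 {dirhodium tetrakis[N-phthaloyl-tert-leucinate]} (2 mol %, the enantiomer that delivers the 2S product), CH2Cl2, 0 °C, slow addition of 11 at high dilution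
Reagents that add atoms: none
Why: Loss of N2 from 11 at the divalent rhodium catalyst gives an electrophilic rhodium-bound carbene at C3, which inserts into one C2–H bond of the benzyl ether through a three-centre, hydride-transfer-like transition state, so that C2–C3 forms and the hydrogen ends on C3. The closest known reaction type is the intramolecular C–H insertion of ortho-alkoxyaryl α-diazoketones to chroman-4-ones under chiral dirhodium carboxylate catalysis. Ring C closes in a 1,6-insertion mode (six-membered cyclic transition state C3–C4–C4a–C8a–O1–C2, closure onto the sp3 carbon C2 with retention). C2 is the only new stereocentre and is under catalyst control: the chiral carboxylate ligand shell decides which of the two enantiotopic benzylic hydrogens is reached, and replacement of the pro-S hydrogen with retention gives 2S. The step needs chemoselectivity for C2–H over attack of the O1 lone pair on the carbene (oxonium ylide, then [1,2]-benzyl Stevens shift to a benzofuranone) and over every other O–H, C–H or C=C bond. The substrate secures this: C2–H is activated by O1 and by the para-silyloxyphenyl ring B; O1 is a weakly basic aryl ether oxygen conjugated to the acyl group; the bulky O5 silyl ether twists the diazoacetyl group out of the plane of ring A (disfavouring the flat five-membered ylide but not the puckered six-membered insertion) and offers neither a basic oxygen nor an activated C–H; no O–H is left; and the geranyl alkenes on C6 are meta to C4a and out of intramolecular reach, while slow addition suppresses carbene dimer formation and intermolecular cyclopropanation.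

Step 9
Reactants: 12 (2S)-6-geranyl-5,7-bis(TBS-oxy)-2-[4-(TBS-oxy)-3,5-dimethoxyphenyl]chroman-4-one
Product: 13 (2S)-6-geranyl-5,7-dihydroxy-2-(4-hydroxy-3,5-dimethoxyphenyl)chroman-4-one
Conditions: Bu4NF, AcOH (slight excess over fluoride), THF, 0 °C
Reagents that add atoms: none
Why: Fluoride-mediated desilylation should cleave the three aryl silyl ethers, while the acetic acid buffer keeps the phenoxide concentration low so that ring C is not opened (retro-oxa-Michael or 4'-phenoxide quinone methide pathway) and the geranyl chain sees no strong acid.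

**Compound list**

1 | syringaldehyde (4-hydroxy-3,5-dimethoxybenzaldehyde) | COc1cc(C=O)cc(OC)c1O | starting material
2 | 4-(TBS-oxy)-3,5-dimethoxybenzaldehyde | COc1cc(C=O)cc(OC)c1O[Si](C)(C)C(C)(C)C | intermediate
3 | [4-(TBS-oxy)-3,5-dimethoxyphenyl]methanol | COc1cc(CO)cc(OC)c1O[Si](C)(C)C(C)(C)C | intermediate
4 | 2,4,6-trihydroxyacetophenone | CC(=O)c1c(O)cc(O)cc1O | starting material
5 | geranyl bromide, (2E)-1-bromo-3,7-dimethylocta-2,6-diene | BrC/C=C(\C)CCC=C(C)C | starting material
6 | 1-(3-geranyl-2,4,6-trihydroxyphenyl)ethan-1-one | CC(=O)c1c(O)cc(O)c(C/C=C(\C)CCC=C(C)C)c1O | intermediate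
7 | 1-[3-geranyl-2,6-dihydroxy-4-(TBS-oxy)phenyl]ethan-1-one | CC(=O)c1c(O)cc(O[Si](C)(C)C(C)(C)C)c(C/C=C(\C)CCC=C(C)C)c1O | intermediate
8 | 1-[3-geranyl-2-hydroxy-4-(TBS-oxy)-6-{[4-(TBS-oxy)-3,5-dimethoxyphenyl]methoxy}phenyl]ethan-1-one | CC(=O)c1c(OCc2cc(OC)c(O[Si](C)(C)C(C)(C)C)c(OC)c2)cc(O[Si](C)(C)C(C)(C)C)c(C/C=C(\C)CCC=C(C)C)c1O | intermediate
9 | 1-[3-geranyl-2,4-bis(TBS-oxy)-6-{[4-(TBS-oxy)-3,5-dimethoxyphenyl]methoxy}phenyl]ethan-1-one | CC(=O)c1c(OCc2cc(OC)c(O[Si](C)(C)C(C)(C)C)c(OC)c2)cc(O[Si](C)(C)C(C)(C)C)c(C/C=C(\C)CCC=C(C)C)c1O[Si](C)(C)C(C)(C)C | intermediate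
10 | trifluoroacetyl diketone: 4,4,4-trifluoro-1-aryl-butane-1,3-dione, aryl as in 9 | O=C(CC(=O)C(F)(F)F)c1c(OCc2cc(OC)c(O[Si](C)(C)C(C)(C)C)c(OC)c2)cc(O[Si](C)(C)C(C)(C)C)c(C/C=C(\C)CCC=C(C)C)c1O[Si](C)(C)C(C)(C)C | intermediate (not isolated)
11 | 2-diazo-1-[3-geranyl-2,4-bis(TBS-oxy)-6-{[4-(TBS-oxy)-3,5-dimethoxyphenyl]methoxy}phenyl]ethan-1-one | [N-]=[N+]=CC(=O)c1c(OCc2cc(OC)c(O[Si](C)(C)C(C)(C)C)c(OC)c2)cc(O[Si](C)(C)C(C)(C)C)c(C/C=C(\C)CCC=C(C)C)c1O[Si](C)(C)C(C)(C)C | intermediate
12 | (2S)-6-geranyl-5,7-bis(TBS-oxy)-2-[4-(TBS-oxy)-3,5-dimethoxyphenyl]chroman-4-one | COc1cc([C@@H]2CC(=O)c3c(cc(O[Si](C)(C)C(C)(C)C)c(C/C=C(\C)CCC=C(C)C)c3O[Si](C)(C)C(C)(C)C)O2)cc(OC)c1O[Si](C)(C)C(C)(C)C | intermediate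
13 | (2S)-6-geranyl-5,7-dihydroxy-2-(4-hydroxy-3,5-dimethoxyphenyl)chroman-4-one | COc1cc([C@@H]2CC(=O)c3c(cc(O)c(C/C=C(\C)CCC=C(C)C)c3O)O2)cc(OC)c1O | target

**Step count and risks**

Total step count: 9. Longest linear sequence: 7 steps (steps 3 to 9 from 4; the branch through steps 1, 2, 5 to 9 is equally long).

Steps most likely to fail:

1. Step 8. The carbene may be captured by the O1 lone pair (ylide formation and benzyl migration to a five-membered ketone) instead of inserting into C2–H, or the catalyst may discriminate poorly between the two benzylic hydrogens. Fallback, setting out from 7 and coming back at 12: the pyranone is built as a chromone and ring B is added enantioselectively.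
   - 7 is etherified at the less hindered phenol with allyl alcohol (PPh3, DIAD, THF) to give allyl ether F1.
   - TBSOTf and 2,6-lutidine give bis-silyl allyl ether F2.
   - Pd(PPh3)4 and morpholine remove the allyl group to give the free phenol F3, whose OH becomes O1.
   - N,N-dimethylformamide dimethyl acetal (toluene, 90 °C) gives enaminone F4, which closes with loss of dimethylamine (PPTS or silica gel) to 6-geranyl-5,7-bis(TBS-oxy)chromone F5.
   - Separately, commercial 4-bromo-2,6-dimethoxyphenol is silylated (TBSCl, imidazole) to aryl bromide F6 and converted (n-BuLi, B(OiPr)3, −78 °C, aqueous work-up) into boronic acid F7.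
   - Conjugate addition of F7 to F5 with Pd(OCOCF3)2 and the enantiomer of 4-tert-butyl-2-(pyridin-2-yl)-4,5-dihydrooxazole that gives the 2S series (NH4PF6, H2O, ClCH2CH2Cl, 60 °C) should give 12.

2. Step 7. The silyl group on O5 may migrate to the neighbouring lithium enolate oxygen, and C-acylation of the twisted, doubly ortho-substituted ketone may be sluggish. Fallback, setting out from 9 and coming back at 11, with no metal enolate: condensation of 9 with N,N-dimethylformamide dimethyl acetal (toluene, 100 °C) gives enaminone F8. Diazo transfer from 4-methylbenzenesulfonyl azide (MeCN, rt) then proceeds by cycloaddition to the enamine double bond and fragmentation, releasing 11 and the N-sulfonyl formamidine.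

3. Step 3. The ambident phenoxide may be alkylated at oxygen or more than once at carbon, consuming the allylic bromide. Fallback, setting out from 5 with commercial phloroglucinol in place of 4, and coming back at 6:
   - Phloroglucinol is converted (NaH, MOMCl, DMF) to 1,3,5-tris(methoxymethoxy)benzene F9.
   - Directed ortho-lithiation between two acetal oxygens (n-BuLi, THF, 0 °C), transmetalation with CuI and alkylation with 5 give 2-geranyl-1,3,5-tris(methoxymethoxy)benzene F10.
   - A second lithiation (n-BuLi, TMEDA) at one of the two equivalent remaining ring positions and acylation with N-methoxy-N-methylacetamide give tris(methoxymethyl) ketone F11.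
   - Mild acid (HCl, MeOH, rt) removes the three acetals and returns 6.

Further compounds
F1 | step 8 | 1-[6-(allyloxy)-3-geranyl-2-hydroxy-4-(TBS-oxy)phenyl]ethan-1-one | CC(=O)c1c(OCC=C)cc(O[Si](C)(C)C(C)(C)C)c(C/C=C(\C)CCC=C(C)C)c1O
F2 | step 8 | 1-[6-(allyloxy)-3-geranyl-2,4-bis(TBS-oxy)phenyl]ethan-1-one | CC(=O)c1c(OCC=C)cc(O[Si](C)(C)C(C)(C)C)c(C/C=C(\C)CCC=C(C)C)c1O[Si](C)(C)C(C)(C)C
F3 | step 8 | 1-[3-geranyl-6-hydroxy-2,4-bis(TBS-oxy)phenyl]ethan-1-one | CC(=O)c1c(O)cc(O[Si](C)(C)C(C)(C)C)c(C/C=C(\C)CCC=C(C)C)c1O[Si](C)(C)C(C)(C)C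
F4 | step 8 | (2E)-3-(dimethylamino)-1-[3-geranyl-6-hydroxy-2,4-bis(TBS-oxy)phenyl]prop-2-en-1-one | CN(C)/C=C/C(=O)c1c(O)cc(O[Si](C)(C)C(C)(C)C)c(C/C=C(\C)CCC=C(C)C)c1O[Si](C)(C)C(C)(C)C
F5 | step 8 | 6-geranyl-5,7-bis(TBS-oxy)-4H-chromen-4-one | O=c1ccoc2cc(O[Si](C)(C)C(C)(C)C)c(C/C=C(\C)CCC=C(C)C)c(O[Si](C)(C)C(C)(C)C)c12
F6 | step 8 | (4-bromo-2,6-dimethoxyphenoxy)(tert-butyl)dimethylsilane | COc1cc(Br)cc(OC)c1O[Si](C)(C)C(C)(C)C
F7 | step 8 | [4-(TBS-oxy)-3,5-dimethoxyphenyl]boronic acid | COc1cc(B(O)O)cc(OC)c1O[Si](C)(C)C(C)(C)C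
F8 | step 7 | (2E)-3-(dimethylamino)-1-[3-geranyl-2,4-bis(TBS-oxy)-6-{[4-(TBS-oxy)-3,5-dimethoxyphenyl]methoxy}phenyl]prop-2-en-1-one | CN(C)/C=C/C(=O)c1c(OCc2cc(OC)c(O[Si](C)(C)C(C)(C)C)c(OC)c2)cc(O[Si](C)(C)C(C)(C)C)c(C/C=C(\C)CCC=C(C)C)c1O[Si](C)(C)C(C)(C)C
F9 | step 3 | 1,3,5-tris(methoxymethoxy)benzene | COCOc1cc(OCOC)cc(OCOC)c1
F10 | step 3 | 2-geranyl-1,3,5-tris(methoxymethoxy)benzene | COCOc1cc(OCOC)c(C/C=C(\C)CCC=C(C)C)c(OCOC)c1
F11 | step 3 | 1-[3-geranyl-2,4,6-tris(methoxymethoxy)phenyl]ethan-1-one | CC(=O)c1c(OCOC)cc(OCOC)c(C/C=C(\C)CCC=C(C)C)c1OCOC
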